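**Retrosynthetic overview**
- The target comes from its hepta-O-benzyl ether by a single global debenzylation at the end.
- Key disconnection: the aryl–carbonyl bond of the 2,4-dihydroxybenzoyl group. The formyl C–H of a cyclohexenecarbaldehyde serves as an acyl anion equivalent and is joined to 2,4-bis(benzyloxy)-1-bromobenzene, so two electrophilic carbons are coupled without an organometallic that would attack the chromanone carbonyl.
- The cyclohexene (second ring formed) comes from an exo- and enantioselective iminium Diels–Alder reaction of (E)-2,4-bis(benzyloxy)cinnamaldehyde with the flavanone-bearing (E)-1-aryl-3-methylbutadiene. This sets all three ring stereocentres.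
- The chromanone ring (first ring formed) comes from Claisen–Schmidt condensation and oxa-Michael closure of a dienylbenzaldehyde with a 2-hydroxyacetophenone, then kinetic resolution to 2S.
- The diene comes from Suzuki coupling of a 5-bromobenzaldehyde with the (E)-dienylboronate made from 2-methylbut-1-en-3-yne.

Assumption: 2,4-bis(benzyloxy)benzaldehyde and 1-[4-(benzyloxy)-2-hydroxyphenyl]ethan-1-one are bought as catalogue items; ring locants in the Why lines are those of the compound names.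

**Route**

Step 1
Reactants: 1 2,4-bis(benzyloxy)benzaldehyde
Product: 2 2,4-bis(benzyloxy)-5-bromobenzaldehyde
Conditions: NBS (1.05 equiv), MeCN, 0 °C to rt
Reagents that add atoms: N-bromosuccinimide, O=C1CCC(=O)N1Br
Why: Electrophilic aromatic bromination goes to C5, which is para to one benzyloxy group, ortho to the other and meta to the formyl group, while C3 between the two ethers is hindered.

Step 2
Reactants: 3 2-methylbut-1-en-3-yne
Product: 4 4,4,5,5-tetramethyl-2-[(1E)-3-methylbuta-1,3-dien-1-yl]-1,3,2-dioxaborolane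
Conditions: HBpin (1.05 equiv), Cp2Zr(H)Cl (5 mol%), Et3N (10 mol%), neat, 60 °C
Reagents that add atoms: pinacolborane, [H]B1OC(C)(C)C(C)(C)O1
Why: Zirconium-catalysed syn, anti-Markovnikov hydroboration of the terminal alkyne gives the E-alkenylboronate and leaves the 1,1-disubstituted alkene alone.

Step 3
Reactants: 2 2,4-bis(benzyloxy)-5-bromobenzaldehyde; 4 4,4,5,5-tetramethyl-2-[(1E)-3-methylbuta-1,3-dien-1-yl]-1,3,2-dioxaborolane
Product: 5 2,4-bis(benzyloxy)-5-[(1E)-3-methylbuta-1,3-dien-1-yl]benzaldehyde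
Conditions: Pd(PPh3)4 (5 mol%), K2CO3 (2 equiv), 1,4-dioxane/H2O (4:1), 80 °C
Reagents that add atoms: none
Why: Suzuki–Miyaura coupling of the aryl bromide with the alkenylboronate proceeds with retention of the E geometry, and the aldehyde and benzyl ethers are inert.

Step 4
Reactants: 5 2,4-bis(benzyloxy)-5-[(1E)-3-methylbuta-1,3-dien-1-yl]benzaldehyde; 6 1-[4-(benzyloxy)-2-hydroxyphenyl]ethan-1-one
Product: 8 rac-7-(benzyloxy)-2-{2,4-bis(benzyloxy)-5-[(1E)-3-methylbuta-1,3-dien-1-yl]phenyl}-2,3-dihydro-4H-chromen-4-one, via chalcone 7 (not isolated)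
Conditions: pyrrolidine (0.5 equiv), EtOH, 75 °C
Reagents that add atoms: none
Why: Amine-mediated Claisen–Schmidt condensation gives the 2'-hydroxychalcone, which closes by 6-endo oxa-Michael addition of the phenol to the chromanone; C2 is formed racemic here and is resolved in step 5.

Step 5
Reactants: 8 rac-7-(benzyloxy)-2-{2,4-bis(benzyloxy)-5-[(1E)-3-methylbuta-1,3-dien-1-yl]phenyl}-2,3-dihydro-4H-chromen-4-one
Product: 9 (2S)-7-(benzyloxy)-2-{2,4-bis(benzyloxy)-5-[(1E)-3-methylbuta-1,3-dien-1-yl]phenyl}-2,3-dihydro-4H-chromen-4-one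
Conditions: Cp*RhCl[(R,R)-TsDPEN] (1 mol%), HCO2H/Et3N (5:2), EtOAc, rt, stopped at about 55% conversion
Reagents that add atoms: none
Why: Kinetic resolution by Noyori-type asymmetric transfer hydrogenation: the (R,R)-catalyst makes 4R alcohols, and hydride delivery anti to the 2-aryl group gives that configuration only from the 2R ketone (cis-2R,4R alcohol), so the 2R enantiomer is consumed and the 2S ketone is recovered, with the diene untouched.

Step 6
Reactants: 1 2,4-bis(benzyloxy)benzaldehyde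
Product: 10 (2E)-3-[2,4-bis(benzyloxy)phenyl]prop-2-enal
Conditions: Ph3P=CHCHO (1.2 equiv), toluene, 80 °C
Reagents that add atoms: (triphenylphosphoranylidene)acetaldehyde, O=CC=P(c1ccccc1)(c1ccccc1)c1ccccc1
Why: Wittig olefination with the stabilised formylmethylene ylide gives the E-enal by a two-carbon homologation.

Step 7
Reactants: 11 4-bromobenzene-1,3-diol
Product: 12 2,4-bis(benzyloxy)-1-bromobenzene
Conditions: BnBr (2.2 equiv), K2CO3 (2.5 equiv), DMF, 50 °C
Reagents that add atoms: benzyl bromide, BrCc1ccccc1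
Why: Williamson ether synthesis on both phenols.

Step 8
Reactants: 9 (2S)-7-(benzyloxy)-2-{2,4-bis(benzyloxy)-5-[(1E)-3-methylbuta-1,3-dien-1-yl]phenyl}-2,3-dihydro-4H-chromen-4-one; 10 (2E)-3-[2,4-bis(benzyloxy)phenyl]prop-2-enal
Product: 13 (1R,2R,6S)-2-{2,4-bis(benzyloxy)-5-[(2S)-7-(benzyloxy)-4-oxo-3,4-dihydro-2H-chromen-2-yl]phenyl}-6-[2,4-bis(benzyloxy)phenyl]-4-methylcyclohex-3-ene-1-carbaldehyde
Conditions: (S)-2-{bis[3,5-bis(trifluoromethyl)phenyl][(triethylsilyl)oxy]methyl}pyrrolidine (20 mol%), CF3CO2H (40 mol%), toluene, rt, 48–72 h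
Reagents that add atoms: none
Why: Iminium-ion-catalysed Diels–Alder reaction: the (S)-diarylprolinol silyl ether shields the Re face of the enal beta-carbon, so the electron-rich diene adds to the Si face (setting C6 as S and C1 as R), with the iminium arm exo as is known for this catalyst class with beta-aryl enals (setting C2 as R); this is the all-trans, all-equatorial isomer, which is also the thermodynamic one at the epimerisable C1, and the regiochemistry follows from bonding of the nucleophilic CH2 terminus of the diene to the beta-carbon.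

Step 9
Reactants: 13 (1R,2R,6S)-2-{2,4-bis(benzyloxy)-5-[(2S)-7-(benzyloxy)-4-oxo-3,4-dihydro-2H-chromen-2-yl]phenyl}-6-[2,4-bis(benzyloxy)phenyl]-4-methylcyclohex-3-ene-1-carbaldehyde; 12 2,4-bis(benzyloxy)-1-bromobenzene
Product: 14 [(1R,2R,6S)-2-{2,4-bis(benzyloxy)-5-[(2S)-7-(benzyloxy)-4-oxo-3,4-dihydro-2H-chromen-2-yl]phenyl}-6-[2,4-bis(benzyloxy)phenyl]-4-methylcyclohex-3-en-1-yl][2,4-bis(benzyloxy)phenyl]methanone
Conditions: Ir[dF(CF3)ppy]2(dtbbpy)PF6 (1 mol%), NiBr2·glyme (10 mol%), dtbbpy (15 mol%), quinuclidine (10 mol%), K2CO3 (1.5 equiv), 12 (3 equiv), 1,4-dioxane, blue LEDs, rt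
Reagents that add atoms: none
Why: Aldehyde C–H arylation by combined photoredox, hydrogen-atom-transfer and nickel catalysis: the quinuclidinium radical cation abstracts the hydridic formyl hydrogen, the resulting nucleophilic acyl radical (an acyl anion equivalent) is captured by the aryl–nickel species from 12 and reductive elimination forms the ketone, joining two carbons that are both electrophilic in their parent forms under conditions too mild to touch the chromanone carbonyl or C2; no new stereocentre is formed and C1 already has the thermodynamic configuration.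

Step 10
Reactants: 14 [(1R,2R,6S)-2-{2,4-bis(benzyloxy)-5-[(2S)-7-(benzyloxy)-4-oxo-3,4-dihydro-2H-chromen-2-yl]phenyl}-6-[2,4-bis(benzyloxy)phenyl]-4-methylcyclohex-3-en-1-yl][2,4-bis(benzyloxy)phenyl]methanone
Product: 15 guangsangon N
Conditions: BCl3 (1 M in CH2Cl2, 14 equiv), pentamethylbenzene (20 equiv), CH2Cl2, −78 °C; MeOH quench, aqueous work-up
Reagents that add atoms: none
Why: Lewis-acid debenzylation with a cation scavenger: BCl3 cleaves the seven aryl benzyl ethers at low temperature and pentamethylbenzene traps the benzyl cations before they alkylate the resorcinol rings, leaving the trisubstituted alkene, both ketones and all four stereocentres unchanged.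

**Compound list**
1 | 2,4-bis(benzyloxy)benzaldehyde | O=Cc1ccc(OCc2ccccc2)cc1OCc1ccccc1 | starting material
2 | 2,4-bis(benzyloxy)-5-bromobenzaldehyde | O=Cc1cc(Br)c(OCc2ccccc2)cc1OCc1ccccc1 | intermediate
3 | 2-methylbut-1-en-3-yne | C=C(C)C#C | starting material
4 | 4,4,5,5-tetramethyl-2-[(1E)-3-methylbuta-1,3-dien-1-yl]-1,3,2-dioxaborolane | C=C(C)/C=C/B1OC(C)(C)C(C)(C)O1 | intermediate
5 | 2,4-bis(benzyloxy)-5-[(1E)-3-methylbuta-1,3-dien-1-yl]benzaldehyde | C=C(C)/C=C/c1cc(C=O)c(OCc2ccccc2)cc1OCc1ccccc1 | intermediate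
6 | 1-[4-(benzyloxy)-2-hydroxyphenyl]ethan-1-one | CC(=O)c1ccc(OCc2ccccc2)cc1O | starting material
7 | (2E)-1-[4-(benzyloxy)-2-hydroxyphenyl]-3-{2,4-bis(benzyloxy)-5-[(1E)-3-methylbuta-1,3-dien-1-yl]phenyl}prop-2-en-1-one (chalcone, not isolated) | C=C(C)/C=C/c1cc(/C=C/C(=O)c2ccc(OCc3ccccc3)cc2O)c(OCc2ccccc2)cc1OCc1ccccc1 | intermediate
8 | rac-7-(benzyloxy)-2-{2,4-bis(benzyloxy)-5-[(1E)-3-methylbuta-1,3-dien-1-yl]phenyl}-2,3-dihydro-4H-chromen-4-one | C=C(C)/C=C/c1cc(C2CC(=O)c3ccc(OCc4ccccc4)cc3O2)c(OCc2ccccc2)cc1OCc1ccccc1 | intermediate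
9 | (2S)-7-(benzyloxy)-2-{2,4-bis(benzyloxy)-5-[(1E)-3-methylbuta-1,3-dien-1-yl]phenyl}-2,3-dihydro-4H-chromen-4-one | C=C(C)/C=C/c1cc([C@@H]2CC(=O)c3ccc(OCc4ccccc4)cc3O2)c(OCc2ccccc2)cc1OCc1ccccc1 | intermediate
10 | (2E)-3-[2,4-bis(benzyloxy)phenyl]prop-2-enal | O=C/C=C/c1ccc(OCc2ccccc2)cc1OCc1ccccc1 | intermediate
11 | 4-bromobenzene-1,3-diol | Oc1ccc(Br)c(O)c1 | starting material
12 | 2,4-bis(benzyloxy)-1-bromobenzene | Brc1ccc(OCc2ccccc2)cc1OCc1ccccc1 | intermediate
13 | (1R,2R,6S)-2-{2,4-bis(benzyloxy)-5-[(2S)-7-(benzyloxy)-4-oxo-3,4-dihydro-2H-chromen-2-yl]phenyl}-6-[2,4-bis(benzyloxy)phenyl]-4-methylcyclohex-3-ene-1-carbaldehyde | CC1=C[C@@H](c2cc([C@@H]3CC(=O)c4ccc(OCc5ccccc5)cc4O3)c(OCc3ccccc3)cc2OCc2ccccc2)[C@H](C=O)[C@@H](c2ccc(OCc3ccccc3)cc2OCc2ccccc2)C1 | intermediate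
14 | [(1R,2R,6S)-2-{2,4-bis(benzyloxy)-5-[(2S)-7-(benzyloxy)-4-oxo-3,4-dihydro-2H-chromen-2-yl]phenyl}-6-[2,4-bis(benzyloxy)phenyl]-4-methylcyclohex-3-en-1-yl][2,4-bis(benzyloxy)phenyl]methanone | CC1=C[C@@H](c2cc([C@@H]3CC(=O)c4ccc(OCc5ccccc5)cc4O3)c(OCc3ccccc3)cc2OCc2ccccc2)[C@H](C(=O)c2ccc(OCc3ccccc3)cc2OCc2ccccc2)[C@@H](c2ccc(OCc3ccccc3)cc2OCc2ccccc2)C1 | intermediate
15 | guangsangon N, [(1R,2R,6S)-6-(2,4-dihydroxyphenyl)-2-{2,4-dihydroxy-5-[(2S)-7-hydroxy-4-oxo-3,4-dihydro-2H-chromen-2-yl]phenyl}-4-methylcyclohex-3-en-1-yl](2,4-dihydroxyphenyl)methanone | CC1=C[C@@H](c2cc([C@@H]3CC(=O)c4ccc(O)cc4O3)c(O)cc2O)[C@H](C(=O)c2ccc(O)cc2O)[C@@H](c2ccc(O)cc2O)C1 | target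

**Step count and risks**

Total step count: 10. Longest linear sequence: 7 (steps 1, 3, 4, 5, 8, 9, 10).

The three steps most likely to fail:

- **Step 8 (Diels–Alder).** The iminium ion of an electron-rich cinnamaldehyde is a weak dienophile, and the exo preference is extrapolated from cyclopentadiene to an acyclic 1-aryl diene. The fallback builds the ring at the ketone oxidation level by a chelation-controlled cycloaddition. It sets out from 9 (with 1 and 6) and comes back at 15, bypassing 13 and 14. Aldol condensation of 1 with 6 (KOH, EtOH, rt) gives (2E)-1-[4-(benzyloxy)-2-hydroxyphenyl]-3-[2,4-bis(benzyloxy)phenyl]prop-2-en-1-one F1. Its chelate with a chiral borate (BH3·THF, AcOH, VANOL; the antipode is chosen for the 1R,2R,6S series) adds to 9 in the exo mode known for this adduct family. This gives [(1R,2R,6S)-2-{2,4-bis(benzyloxy)-5-[(2S)-7-(benzyloxy)-4-oxo-3,4-dihydro-2H-chromen-2-yl]phenyl}-6-[2,4-bis(benzyloxy)phenyl]-4-methylcyclohex-3-en-1-yl][4-(benzyloxy)-2-hydroxyphenyl]methanone F2. BCl3 with pentamethylbenzene then removes its six benzyl groups to give 15.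

- **Step 9 (aldehyde C–H arylation).** The formyl group is flanked by two aryl-bearing carbons, the aryl bromide is electron-rich and ortho-substituted, and the doubly activated C2–H and the benzylic ether C–H bonds could compete in hydrogen abstraction. The fallback reverses the polarity of the union. It sets out from 13 and comes back at 14. [2,4-Bis(benzyloxy)phenyl]magnesium bromide F3, made from 12 and Mg in THF, is added to 13 at −78 °C; the formyl group is far more electrophilic than the vinylogous-ester-like chromanone carbonyl. This gives [(1R,2R,6S)-2-{2,4-bis(benzyloxy)-5-[(2S)-7-(benzyloxy)-4-oxo-3,4-dihydro-2H-chromen-2-yl]phenyl}-6-[2,4-bis(benzyloxy)phenyl]-4-methylcyclohex-3-en-1-yl][2,4-bis(benzyloxy)phenyl]methanol F4 as a mixture of carbinol epimers. Oxidation with Dess–Martin periodinane gives 14.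

- **Step 5 (kinetic resolution).** The selectivity factor is untested for a flavanone with an ortho-benzyloxy, diene-bearing ring B, and the yield cannot exceed 50%. The fallback replaces resolution by enantioselective ring closure. It sets out from 5 and 6 and comes back at 9. The condensation is stopped at chalcone 7 (KOH, EtOH, rt, isolated), and 7 is cyclised by asymmetric intramolecular oxa-Michael addition with a quinine-derived bifunctional thiourea (or its quinidine-derived pseudoenantiomer, whichever gives 2S), giving 9 directly. It makes no compound outside the list (F0).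

Further compounds
F1 | step 8 | (2E)-1-[4-(benzyloxy)-2-hydroxyphenyl]-3-[2,4-bis(benzyloxy)phenyl]prop-2-en-1-one | O=C(/C=C/c1ccc(OCc2ccccc2)cc1OCc1ccccc1)c1ccc(OCc2ccccc2)cc1O
F2 | step 8 | [(1R,2R,6S)-2-{2,4-bis(benzyloxy)-5-[(2S)-7-(benzyloxy)-4-oxo-3,4-dihydro-2H-chromen-2-yl]phenyl}-6-[2,4-bis(benzyloxy)phenyl]-4-methylcyclohex-3-en-1-yl][4-(benzyloxy)-2-hydroxyphenyl]methanone | CC1=C[C@@H](c2cc([C@@H]3CC(=O)c4ccc(OCc5ccccc5)cc4O3)c(OCc3ccccc3)cc2OCc2ccccc2)[C@H](C(=O)c2ccc(OCc3ccccc3)cc2O)[C@@H](c2ccc(OCc3ccccc3)cc2OCc2ccccc2)C1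
F3 | step 9 | [2,4-bis(benzyloxy)phenyl]magnesium bromide | Br[Mg]c1ccc(OCc2ccccc2)cc1OCc1ccccc1
F4 | step 9 | [(1R,2R,6S)-2-{2,4-bis(benzyloxy)-5-[(2S)-7-(benzyloxy)-4-oxo-3,4-dihydro-2H-chromen-2-yl]phenyl}-6-[2,4-bis(benzyloxy)phenyl]-4-methylcyclohex-3-en-1-yl][2,4-bis(benzyloxy)phenyl]methanol (carbinol epimers) | CC1=C[C@@H](c2cc([C@@H]3CC(=O)c4ccc(OCc5ccccc5)cc4O3)c(OCc3ccccc3)cc2OCc2ccccc2)[C@H](C(O)c2ccc(OCc3ccccc3)cc2OCc2ccccc2)[C@@H](c2ccc(OCc3ccccc3)cc2OCc2ccccc2)C1
F0 | step 5 | none | none
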